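The easy step is one addition: target plus over-reaction product, called S, counts the charge that has gone past the open intermediate.

| flask | starting material | solid partner | protic impurity | remark | time |
|---|---|---|---|---|---|
| south-east | 1.5 M | 1.8 M | 0.42 M | run made earlier |  |
| north-west | 1.5 M | 1.8 M | 0.66 M | run made earlier |  |
| north-east | 2.2 M | 1.8 M | 0.30 M | run made earlier |  |
| teal | 1.5 M | 1.80 M | 0.300 M |  | 90 h |
| blue | 1.5 M | 1.80 M | 0.300 M |  | 30 h |

| run | time / h | over-reaction product / % | target / % | open intermediate / % | starting material / % |
|---|---|---|---|---|---|
| south-east | 1.33 | 0.3 | 0 | 11.2 | 84.3 |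
| south-east | 2.00 | 0 | 0 | 18.3 | 79.4 |
| south-east | 3.00 | 1.5 | 0.7 | 24.3 | 70.0 |
| south-east | 5.00 | 0.1 | 1.2 | 33.4 | 56.6 |
| south-east | 8.00 | 0 | 2.3 | 46.4 | 40.1 |
| south-east | 12.0 | 2.6 | 4.1 | 53.9 | 28.5 |
| south-east | 20.0 | 7.1 | 7.8 | 58.5 | 12.2 |
| north-west | 1.33 | 0 | 2.3 | 11.2 | 84.2 |
| north-west | 2.00 | 0 | 0.4 | 17.4 | 77.0 |
| north-west | 3.00 | 0 | 0.3 | 23.7 | 67.7 |
| north-west | 5.00 | 0 | 0.5 | 34.2 | 52.8 |
| north-west | 8.00 | 0 | 2.0 | 42.8 | 37.7 |
| north-west | 12.0 | 2.4 | 3.0 | 51.9 | 24.3 |
| north-west | 20.0 | 5.5 | 6.7 | 52.5 | 12.4 |
| north-east | 1.33 | 1.4 | 0 | 12.4 | 85.7 |
| north-east | 2.50 | 0 | 0 | 21.4 | 78.4 |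
| north-east | 5.00 | 0.4 | 0.1 | 34.2 | 58.1 |
| north-east | 10.0 | 0.5 | 1.4 | 53.3 | 34.3 |
| north-east | 20.0 | 3.8 | 5.4 | 63.9 | 15.9 |

(scatter of a reading: 1 percentage point)

- as a solid, counted per litre of solution: solid partner
- the numbers in the tables scatter by 1 percentage point (one standard deviation)
- at the start none of the solid partner is in solution

- which of these there is most of at the end, counted by the starting material in it, teal (starting material / over-reaction product / open intermediate / target)
- which of these there is most of at the end, counted by the starting material in it, blue (starting material / over-reaction product / open intermediate / target)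
- final amount of the leader among these, as a percentage of the starting material charged, in teal
- final amount of the leader among these, as a percentage of the starting material charged, in blue

Teal and blue are one recipe read at different times, with the starting-material and partner charges of the south-east run. Over the last stretch of that run S rose from 6.70% to 14.9%, so the mean flow 0.0103 /h, called w, the rise of S per hour as a share of the charge, is a reading carrying the scatter of its columns. At 20.0 h the columns miss 14.4% of the charge in the south-east run and 22.9% in the north-west run, in step with the impurity, so the ceiling, an estimate for the recipe of teal and blue, is 89.7%.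

If the flow holds at w, S stands at 25.1% in blue and 86.7% in teal. If instead the flow shrinks with the pool of starting material plus open intermediate, at 0.0134 /h of the pool, S stands at 23.8% in blue. In teal, with target taken at its last reading of 7.8%, over-reaction product then stands at 50.1%.

Earlier in that run the flow was 0.00333 /h, less than w, while the pool stood larger. In these readings of the south-east run the flow grew while the pool shrank, so this reckoning keeps to the upper version: with target again at 7.8%, over-reaction product leads teal near 78.9%. Open intermediate leads blue near 60.3%, the ceiling less S and less the starting material carried forward from its last fall.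

The forecast names open intermediate at 53% for blue, lower than this reckoning, and over-reaction product at 58% for teal, lower again, adding of teal: “This is uncertain because partner depletion could stall the over-reaction.”

The flask gives over-reaction product at 84.6% in teal and open intermediate at 54.3% in blue.

    starting material + protic impurity → quenched substrate (k = 1.70 × 10⁻⁵ /M/s)
    solid partner ⇌ fresh partner, rate k2*(cs2 - [fresh partner]) while solid is left; crystals form when [fresh partner] > cs2 (solubility = 1.30 M, k = 1.20 × 10⁻⁵ /s)
    open intermediate + second intermediate → target (k = 3.10 × 10⁻⁴ /M/s)
    fresh partner → second intermediate (k = 9.00 × 10⁻⁶ /s)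
    target → over-reaction product (k = 3.20 × 10⁻⁵ /s)
    starting material ⇌ open intermediate (K = 23.0, k = 2.60 × 10⁻⁵ /s)

S is 27.6% in blue and 87.2% in teal, so the mean flow between those readings is 0.00994 /h, beside w at 0.0103 /h. At 45.0 h teal holds 37.1% of over-reaction product beside 35.9% of open intermediate. Carried to 30 h, w gives S of 25.1% with no term for impurity, and the flask like blue but with 0.75 M of protic impurity holds open intermediate at 42.5% and S at 27.2%.

Readings and results stem from a simulated flask on assumed constants; the scatter is artificial.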